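C1 = C(OH)(C7H2OBz), C2 = C=O, C3 = CH2, C4 = CHOH, C5 = CHOBz, C6 = CHOH; β is the ring face that carries C7, α is the face of C1–OH.
14 ⇒ 13 (C2 ketone masked as a spiro-1,3-dithiane, a temporary ring) ⇒ 12 (C4 raised to the ketone level).
12 ⇒ linear ynone aldehyde 9 + propane-1,3-dithiol 10: the C5–C6 aldol bond and both C2–S bonds are cut, and 9 holds one stereocentre (C1).
Enabling feature: in the cyclohexane ring the C5 benzoate and the free C6 hydroxyl lie next to the C4 oxygen, so C4(=O)–C5H(OBz)–C6H(OH) is an aldol retron. C2=O and C4–O are 1,3-related (ynone retron), and C1–OH sits α to C6 (chelation handle).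
9 ⇒ 6 + 8 (acyl Sonogashira); 6 ⇒ achiral 2-ethynylglycerol 4 (catalytic desymmetrising benzoylation sets C1) ⇒ 1 + 2. Ring order: dithiane ring, then carbocycle in the same flask, dithiane ring removed last.

Key step: step 7

Assumption: the sense of induction in step 3 follows the ligand antipode. The (R,R) ligand is written, and the (S,S) ligand is used instead if that is the one that delivers (R)-5.

Step 1
Reactants: 1 2,2-dimethyl-1,3-dioxan-5-one; 2 ethynylmagnesium bromide
Product: 3 5-ethynyl-2,2-dimethyl-1,3-dioxan-5-ol
Conditions: HC≡CMgBr (1.2 equiv), THF, 0 °C to rt; sat. aq NH4Cl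
Reagents that add atoms: none
Why: Grignard 1,2-addition of an alkynyl nucleophile to an inductively activated, symmetrical ketone; no stereocentre arises because the two CH2O arms are identical.

Step 2
Reactants: 3 5-ethynyl-2,2-dimethyl-1,3-dioxan-5-ol
Product: 4 2-ethynylpropane-1,2,3-triol (achiral, two enantiotopic CH2OH arms)
Conditions: AcOH/H2O (4:1), 40 °C; evaporation
Reagents that add atoms: none
Why: Acid-catalysed acetal hydrolysis frees the triol, and all volatile components leave on evaporation, which suits the water-soluble product.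

Step 3
Reactants: 4 2-ethynylpropane-1,2,3-triol
Product: 5 (2R)-2-hydroxy-2-(hydroxymethyl)but-3-yn-1-yl benzoate
Conditions: BzCl (1.0 equiv), Et3N (1.1 equiv), CuCl2 (10 mol %), (R,R)-Ph-BOX [2,2'-isopropylidenebis((4R)-4-phenyl-2-oxazoline), 11 mol %], THF, 0 °C
Reagents that add atoms: benzoyl chloride, O=C(Cl)c1ccccc1
Why: Enantioselective desymmetrising monobenzoylation of a 2-substituted glycerol: the chiral divalent-copper complex binds the tertiary OH and one of the two enantiotopic primary OH groups as a five-membered chelate and only that bound oxygen is acylated, which sets C1 by catalyst control and installs the C7 benzoate.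

Step 4
Reactants: 5 (2R)-2-hydroxy-2-(hydroxymethyl)but-3-yn-1-yl benzoate
Product: 6 (2S)-2-formyl-2-hydroxybut-3-yn-1-yl benzoate
Conditions: Dess–Martin periodinane (1.2 equiv), CH2Cl2, 0 °C to rt, carried out directly after step 3
Reagents that add atoms: none
Why: Dess–Martin oxidation converts only the primary alcohol (C6) into the aldehyde under near-neutral conditions, and it locks C1 because the two arms can no longer be exchanged by benzoyl migration.

Step 5
Reactants: 7 2-(benzoyloxy)acetic acid
Product: 8 2-(benzoyloxy)acetyl chloride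
Conditions: (COCl)2 (1.2 equiv), DMF (cat.), CH2Cl2, 0 °C to rt; evaporation
Reagents that add atoms: oxalyl chloride, O=C(Cl)C(=O)Cl
Why: Acid chloride formation through chloroiminium (Vilsmeier-type) activation of the acid, to which the benzoate ester is inert.

Step 6
Reactants: 6 (2S)-2-formyl-2-hydroxybut-3-yn-1-yl benzoate; 8 2-(benzoyloxy)acetyl chloride
Product: 9 (2S)-2-formyl-2-hydroxy-5-oxohex-3-yne-1,6-diyl dibenzoate
Conditions: PdCl2(PPh3)2 (2 mol %), CuI (4 mol %), Et3N (1.1 equiv), THF, 0 °C to rt, slow addition of 8
Reagents that add atoms: none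
Why: Acyl Sonogashira coupling (oxidative addition of the acid chloride to zerovalent palladium, transmetalation from the copper acetylide, reductive elimination) should give the ynone under conditions mild enough for the aldehyde, the tertiary alcohol and both benzoates, with C1 untouched.

Step 7
Reactants: 9 (2S)-2-formyl-2-hydroxy-5-oxohex-3-yne-1,6-diyl dibenzoate; 10 propane-1,3-dithiol
Product: 12 [(7S,8S,9S)-9-(benzoyloxy)-7,8-dihydroxy-10-oxo-1,5-dithiaspiro[5.5]undecan-7-yl]methyl benzoate (C1–OH and C6–OH α; C7 and C5–OBz β), via keto dithiane aldehyde 11 (not isolated)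
Conditions: 10 (1.0 equiv), i-Pr2NEt (3 equiv), CH2Cl2, −40 to 0 °C; then MgBr2·OEt2 (2.5 equiv), −20 °C to rt; pH 7 phosphate buffer
Reagents that add atoms: none
Why: Proposed new method: the amine-generated thiolate of 10 adds to the ynone β-carbon C2 and the second sulfur follows by a 6-exo-trig thia-Michael addition that closes the 1,3-dithiane, so the linear C1–C2≡C3–C4 rod, across which C5 and C6 cannot meet, becomes an sp3 hinge (11) with a gem-disubstituent effect; MgBr2·OEt2/i-Pr2NEt then soft-enolises the C4 ketone toward C5 and the enolate attacks the C6 aldehyde in a 6-(enolendo)-exo-trig aldol that closes the carbocycle. The closest known reaction types are the base-mediated double conjugate addition of propane-1,3-dithiol to ynones, which gives β-keto dithianes, and the magnesium halide/tertiary amine direct aldol addition; what is new is their merger in one flask as a carbocyclisation. C6 is controlled by C1: divalent magnesium ties C1–OH and C6=O into a nearly flat five-membered chelate, which fits only the chair with C1–O axial, C7 equatorial and C6=O equatorial, so the new C6–OH should be cis to C1–OH, and the alternative axial C6–O would be syn-axial to the axial C–S bond at C2. C5 is an epimerisable α-benzoyloxy ketone centre and should settle equatorial, trans to C6–OH. The step needs chemoselectivity of the dithiol for the ynone over the aldehyde, secured by the soft thiolate/soft acceptor match under basic conditions in which hemithioacetals revert and by the neopentyl, α-oxygenated C6 that resists thionium formation. It also needs regioselective enolisation, secured because C5–H is acidified by both the ketone and the chelating benzoate, whereas a C3 enolate could only close a four-membered ring.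

Step 8
Reactants: 12 [(7S,8S,9S)-9-(benzoyloxy)-7,8-dihydroxy-10-oxo-1,5-dithiaspiro[5.5]undecan-7-yl]methyl benzoate
Product: 13 [(7S,8S,9R,10R)-9-(benzoyloxy)-7,8,10-trihydroxy-1,5-dithiaspiro[5.5]undecan-7-yl]methyl benzoate (new C4–OH β, cis to C5–OBz)
Conditions: Li(s-Bu)3BH (lithium tri-sec-butylborohydride, 3.3 equiv), THF, −78 °C; AcOH quench at −78 °C
Reagents that add atoms: none
Why: Diastereoselective ketone reduction with a bulky trialkylborohydride: in the chair of 12 (C7, C5–OBz and C6–OH equatorial) the axial C–S bond at C2 is syn-axial to the axial trajectory at C4, so hydride should arrive along the equatorial path from the α face and place C4–OH axial on the β face, while the cold acidic quench limits benzoyl migration.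

Step 9
Reactants: 13 [(7S,8S,9R,10R)-9-(benzoyloxy)-7,8,10-trihydroxy-1,5-dithiaspiro[5.5]undecan-7-yl]methyl benzoate
Product: 14 [(1S,2S,3R,4R)-3-(benzoyloxy)-1,2,4-trihydroxy-6-oxocyclohexyl]methyl benzoate (target; route locants 1S,4R,5R,6S)
Conditions: MeI (excess), CaCO3, MeCN/H2O (9:1), 40 °C
Reagents that add atoms: water, O
Why: Alkylative dithioacetal hydrolysis (S-methylation, thionium formation, capture by water) under buffered neutral conditions should unveil the C2 ketone without β-elimination of C4–OH, acyl migration or change at any stereocentre.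

Compound list
1 | 2,2-dimethyl-1,3-dioxan-5-one | CC1(C)OCC(=O)CO1 | starting material
2 | ethynylmagnesium bromide | C#C[Mg]Br | starting material
3 | 5-ethynyl-2,2-dimethyl-1,3-dioxan-5-ol | CC1(C)OCC(O)(C#C)CO1 | intermediate
4 | 2-ethynylpropane-1,2,3-triol | C#CC(O)(CO)CO | intermediate
5 | (2R)-2-hydroxy-2-(hydroxymethyl)but-3-yn-1-yl benzoate | C#C[C@@](O)(CO)COC(=O)c1ccccc1 | intermediate
6 | (2S)-2-formyl-2-hydroxybut-3-yn-1-yl benzoate | C#C[C@@](O)(C=O)COC(=O)c1ccccc1 | intermediate
7 | 2-(benzoyloxy)acetic acid | O=C(O)COC(=O)c1ccccc1 | starting material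
8 | 2-(benzoyloxy)acetyl chloride | O=C(Cl)COC(=O)c1ccccc1 | intermediate
9 | (2S)-2-formyl-2-hydroxy-5-oxohex-3-yne-1,6-diyl dibenzoate | O=C(COC(=O)c1ccccc1)C#C[C@@](O)(C=O)COC(=O)c1ccccc1 | intermediate
10 | propane-1,3-dithiol | SCCCS | starting material
11 | (2S)-2-{2-[3-(benzoyloxy)-2-oxopropyl]-1,3-dithian-2-yl}-2-formyl-2-hydroxyethyl benzoate (keto dithiane aldehyde) | O=C(COC(=O)c1ccccc1)CC1(SCCCS1)[C@@](O)(C=O)COC(=O)c1ccccc1 | intermediate
12 | [(7S,8S,9S)-9-(benzoyloxy)-7,8-dihydroxy-10-oxo-1,5-dithiaspiro[5.5]undecan-7-yl]methyl benzoate | O=C(OC[C@@]1(O)C2(SCCCS2)CC(=O)[C@@H](OC(=O)c2ccccc2)[C@@H]1O)c1ccccc1 | intermediate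
13 | [(7S,8S,9R,10R)-9-(benzoyloxy)-7,8,10-trihydroxy-1,5-dithiaspiro[5.5]undecan-7-yl]methyl benzoate | O=C(OC[C@@]1(O)C2(SCCCS2)C[C@@H](O)[C@@H](OC(=O)c2ccccc2)[C@@H]1O)c1ccccc1 | intermediate
14 | [(1S,2S,3R,4R)-3-(benzoyloxy)-1,2,4-trihydroxy-6-oxocyclohexyl]methyl benzoate | O=C(OC[C@@]1(O)C(=O)C[C@@H](O)[C@@H](OC(=O)c2ccccc2)[C@@H]1O)c1ccccc1 | target

Total step count: 9. Longest linear sequence: 8 (steps 1–4 and 6–9).

Steps most likely to fail

Step 7. The sequence may stall after the first thiol addition at the crowded C2. The thiol may be captured by the aldehyde. The magnesium-bound hydroxy aldehyde may undergo an α-ketol shift, or chelate control over the aldehyde face may erode. The fallback separates the events with known chemistry and keeps C6 masked; it sets out from 5 and comes back at 12. 2,2-Dimethoxypropane with pyridinium p-toluenesulfonate ties C1–OH and C6–OH into the dioxolane benzoate F1, which also stops benzoyl migration. Acyl Sonogashira coupling with 8 gives the protected ynone F2. Base-mediated double conjugate addition of 10 gives the keto dithiane acetonide F3, with no aldehyde present and with the C1 substituents tied back. Aqueous acetic acid frees the keto dithiane diol F4. Parikh–Doering oxidation then gives 11, now isolated, and a separate MgBr2·OEt2/i-Pr2NEt aldol addition leads to 12.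

Step 6. The amine may dehydrochlorinate the enolisable acid chloride to a ketene, which would then acylate the tertiary hydroxyl, and this consumes the coupling partner. The fallback replaces the acid chloride by an acyl donor that cannot form a ketene under these conditions; it sets out from 8 (with 6) and comes back at 9. Ethanethiol and Et3N convert 8 into the thioester S-ethyl 2-(benzoyloxy)ethanethioate F5. This is joined to 6 by the known palladium-catalysed thioester–terminal alkyne coupling (PdCl2(dppf), tri(2-furyl)phosphine, CuI, Et3N, DMF, 50 °C) to give 9.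

Step 8. Hydride may be delivered from both faces of C4, and the C5 benzoyl group may wander to the neighbouring lithium alkoxides. The fallback removes the free hydroxyls and adds reagent control; it sets out from 12 and comes back at 13. 2-Methoxypropene with pyridinium p-toluenesulfonate bridges the cis C1/C6 diol as the ketone acetonide F6, which keeps the same chair. Corey–Bakshi–Shibata reduction (the B-methyl oxazaborolidine antipode matched to the substrate bias, BH3·SMe2) gives the alcohol acetonide F7 through a non-basic boron alkoxide. Aqueous acetic acid then releases 13.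

Further compounds
F1 | step 7 | [(4R)-4-ethynyl-2,2-dimethyl-1,3-dioxolan-4-yl]methyl benzoate | C#C[C@]1(COC(=O)c2ccccc2)COC(C)(C)O1
F2 | step 7 | C1,C6-O-isopropylidene ynone (4-[4-(benzoyloxymethyl)-2,2-dimethyl-1,3-dioxolan-4-yl]-2-oxobut-3-yn-1-yl benzoate) | O=C(COC(=O)c1ccccc1)C#C[C@]1(COC(=O)c2ccccc2)COC(C)(C)O1
F3 | step 7 | keto dithiane acetonide | O=C(COC(=O)c1ccccc1)CC1(SCCCS1)[C@]1(COC(=O)c2ccccc2)COC(C)(C)O1
F4 | step 7 | keto dithiane diol | O=C(COC(=O)c1ccccc1)CC1(SCCCS1)[C@@](O)(CO)COC(=O)c1ccccc1
F5 | step 6 | S-ethyl 2-(benzoyloxy)ethanethioate | CCSC(=O)COC(=O)c1ccccc1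
F6 | step 8 | C1,C6-O-isopropylidene derivative of 12 | O=C(OC[C@]12OC(C)(C)O[C@H]1[C@H](OC(=O)c1ccccc1)C(=O)CC21SCCCS1)c1ccccc1
F7 | step 8 | C1,C6-O-isopropylidene derivative of 13 | O=C(OC[C@]12OC(C)(C)O[C@H]1[C@H](OC(=O)c1ccccc1)[C@H](O)CC21SCCCS1)c1ccccc1
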